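| setting | alder | oak | birch | flask |
|---|---|---|---|---|
| substrate | 5 mM | 5 mM | 2.5 mM | 5.0 mM |
| first nucleophile | 0.55 equiv | 2.2 equiv | 1.1 equiv | 1.10 equiv |
| gas | 1.9 mM (held) | 1.9 mM (held) | 1.9 mM (held) | 1.9 mM (held) |
| remark | run made earlier | run made earlier | run made earlier |  |
| time |  |  |  | 4.0 h |

| run | time / h | other capture product / % | target / % | substrate / % |
|---|---|---|---|---|
| alder | 0.250 | 58.8 | 41.4 | 0 |
| alder | 0.417 | 58.8 | 41.0 | 0 |
| alder | 0.667 | 58.5 | 40.8 | 0.3 |
| alder | 0.833 | 58.5 | 41.1 | 0.1 |
| alder | 1.33 | 58.1 | 41.4 | 0 |
| alder | 2.00 | 59.0 | 41.4 | 0 |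
| alder | 3.00 | 59.1 | 41.8 | 0 |
| oak | 0.250 | 20.2 | 79.7 | 0 |
| oak | 0.417 | 19.9 | 80.0 | 0.3 |
| oak | 0.667 | 20.0 | 79.9 | 0 |
| oak | 0.833 | 19.9 | 80.0 | 0 |
| oak | 1.33 | 19.8 | 79.4 | 0 |
| oak | 2.00 | 19.7 | 80.1 | 0 |
| oak | 3.00 | 20.0 | 79.7 | 0.5 |
| birch | 0.667 | 51.4 | 49.1 | 0.2 |
| birch | 1.33 | 51.0 | 49.0 | 0 |
| birch | 2.00 | 51.4 | 48.8 | 0.3 |
| birch | 2.50 | 51.4 | 48.8 | 0 |
| birch | 3.00 | 51.2 | 48.7 | 0.4 |

(scatter of a reading: 0.3 percentage points)

- at the start none of the gas is in solution

- share of other capture product in other capture product plus target at 3.0 s
- share of other capture product in other capture product plus target at 4.0 min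
- share of other capture product in other capture product plus target at 4.0 h
- which of other capture product and target there is more of at 4.0 h

**Slow beginnings.** Slowness at the start lies before these readings. The alder run shows substrate at 0 % by 0.250 h, and target then moves by 0.4 percentage points up to 3.00 h, against a scatter of 0.3 points. So the alder readings show a reaction that has ended, not how it began, and what formed early stays in them. The exact time of the flask at 4.0 h need not be known well.

**What matters.** Gas was held at 1.9 mM in alder, oak, birch and the flask, so its level sits inside any ratio read from them. The charge of first nucleophile does matter: from alder to oak, other capture product falls from 59.1 % to 20.0 %. Since first nucleophile falls during a run, its curve is replaced here by its mean, the charge minus half the target.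

**The number.** In the birch run, target over other capture product, divided by that mean, reads 0.444 mM⁻¹: the capture ratio, a selectivity factor at held gas. Requiring target plus other capture product to equal the substrate, this reckoning gives the flask 3.17 mM of target, so a share of 36.5 % for other capture product. The alder run uses more of its first nucleophile than birch, which strains the mean. Its ratio reads 0.415 mM⁻¹, and that moves the flask's share to 37.9 %. Put on the full charge of first nucleophile, the ratio gives 29.0 %, a rough figure for the start. No run reads that early.

**The forecast.** The forecast gives 12 % at 3.0 s, 36.3 % at 4.0 min, 37 % at 4.0 h, and target ahead, holding that “the 3 s share is lower and poorly known”. This reckoning's end share is 36.5 %, close to the forecast's.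

**The result.** The flask gives 24.0 % at 3.0 s, 37.1 % at 4.0 min and 37.1 % at 4.0 h, with target ahead at 62.9 %. Second nucleophile approaches its level of 1.70 mM with a time constant of 0.837 s, shorter than 3.0 s. With 43 % of first nucleophile left, the mean is 3.93 mM, and the capture ratio turns that into 1.74 for target over other capture product. The flask shows 1.70.

    first nucleophile + intermediate → target (k = 14700 M⁻¹ s⁻¹)
    second nucleophile + intermediate → other capture product (k = 20600 M⁻¹ s⁻¹)
    gas ⇌ second nucleophile, rate k3*(csat - [second nucleophile]) (kL = 1.07 s⁻¹)
    substrate → intermediate (k = 0.0767 s⁻¹)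
    second nucleophile → decomposed reagent (k = 0.125 s⁻¹)
    2 substrate → self-condensation product (k = 0.00238 M⁻¹ s⁻¹)

**Second flask.** A neighbour flask charged with 4.40 equiv of first nucleophile, other charges unchanged, gets from the capture ratio a share of 10.2 % for other capture product. Computed, it ends at 10.2 %.

All runs are calculated for substances that don't exist, noise included.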